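**Retrosynthetic overview**
Numbering: pinane C1–C7 (spiro C2 = C1′); cyclopentane C1′–C5′ (isopropyl on C3′, spiro C2′ = C1″); cyclohexenedione C1″–C6″ (C2″=O, C3″–Me, C4″–OMe, C5″Me2, C6″=O).
Enabling feature: the six-membered ring is a masked cyclohexane-1,3,5-trione (C2″, C4″, C6″ at the carbonyl level, non-enolisable C5″Me2, one acidic C3″–H). It therefore divides into a dimethylmalonyl unit (C4″–C5″–C6″) and an ethyl ketone (C3″ with its methyl, C2″, C1″).
Disconnections: C4″–OMe (O-methylation) ⇒ spiro trione ⇒ one-pot [3+3] double Claisen (C3″–C4″ intermolecular, then ring closure C1″–C6″) ⇒ cyclopentyl ethyl ketone + dimethyl dimethylmalonate.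
Ketone ⇒ asymmetric 1,4-addition of isopropyl (C3′) ⇒ cyclopentenyl ketone ⇒ aldol condensation (C2′–C3′) ⇒ conjugate addition creating quaternary C2 ⇒ nopinylidene ethyl ketone ⇒ nopinone ⇒ (+)-β-pinene.
Ring order: pinane (chiral pool), cyclopentane (step 5), cyclohexenedione (step 7); stereocentres C2 (step 4), C3′ (step 6), C2′ (step 7).

Key step: step 7

Remark: the pinane unit of the target corresponds to (1R,5R)-(+)-β-pinene, which is assumed to be purchased enantiopure; the alkenes of 5 and 6 are drawn as E (E/Z is immaterial) and the trione 17 as its 4″-enol.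

Step 1
Reactants: 1 (1R,5R)-(+)-β-pinene
Product: 3 (1S,5R)-(−)-nopinone, via ozonide 2 (not isolated)
Conditions: O3, CH2Cl2, −78 °C; then Me2S, −78 → 25 °C
Reagents that add atoms: ozone, [O-][O+]=O
Why: Ozonolysis (Criegee mechanism) with reductive work-up cleaves only the exocyclic C2=CH2 bond and leaves both ring stereocentres untouched.

Step 2
Reactants: 3 (1S,5R)-(−)-nopinone; 4 diethyl {2-[methoxy(methyl)amino]-2-oxoethyl}phosphonate
Product: 5 (E)-2-[(1S,5R)-6,6-dimethylbicyclo[3.1.1]heptan-2-ylidene]-N-methoxy-N-methylacetamide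
Conditions: NaH, THF, 0 → 66 °C
Reagents that add atoms: none
Why: Horner–Wadsworth–Emmons olefination of the ketone with a stabilised phosphonate gives the unsaturated Weinreb amide; the alkene geometry is irrelevant because this carbon becomes sp3 in step 4.

Step 3
Reactants: 5 (E)-2-[(1S,5R)-6,6-dimethylbicyclo[3.1.1]heptan-2-ylidene]-N-methoxy-N-methylacetamide
Product: 6 (E)-1-[(1S,5R)-6,6-dimethylbicyclo[3.1.1]heptan-2-ylidene]butan-2-one
Conditions: EtMgBr, THF, −20 → 0 °C; aq. NH4Cl
Reagents that add atoms: ethylmagnesium bromide, CC[Mg]Br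
Why: Weinreb ketone synthesis: the chelated tetrahedral adduct stops at mono-addition and collapses on work-up to the ethyl enone, the hindered β,β-disubstituted alkene resisting 1,4-addition.

Step 4
Reactants: 6 (E)-1-[(1S,5R)-6,6-dimethylbicyclo[3.1.1]heptan-2-ylidene]butan-2-one; 7 [2-(1,3-dioxolan-2-yl)ethyl]magnesium bromide
Product: 9 1-{(1R,2S,5R)-2-[2-(1,3-dioxolan-2-yl)ethyl]-6,6-dimethylbicyclo[3.1.1]heptan-2-yl}butan-2-one, via silyl enol ether 8 (not isolated)
Conditions: CuBr·SMe2 (10 mol %), Me3SiCl, THF, −40 → 0 °C; then K2CO3 (cat.), MeOH, 25 °C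
Reagents that add atoms: none
Why: Copper-catalysed, Me3SiCl-accelerated conjugate addition of a Grignard reagent to a β,β-disubstituted enone creates quaternary C2; the nucleophile enters anti to the gem-dimethyl bridge (as reagents do on β-pinene), so the acetal arm ends anti and the ketone arm syn to CMe2, as the target requires.

Step 5
Reactants: 9 1-{(1R,2S,5R)-2-[2-(1,3-dioxolan-2-yl)ethyl]-6,6-dimethylbicyclo[3.1.1]heptan-2-yl}butan-2-one
Product: 12 1-[(1S,2S,5R)-6,6-dimethylspiro[bicyclo[3.1.1]heptane-2,1′-cyclopent[2]en]-2′-yl]propan-1-one, via keto aldehyde 10 (not isolated), via aldol 11 (not isolated)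
Conditions: PPTS (10 mol %), acetone–H2O, 50 °C; then KOH (0.3 equiv), MeOH, 25 °C
Reagents that add atoms: none
Why: Acetal hydrolysis followed by base-mediated intramolecular aldol condensation, in which the ketone enolate attacks the more electrophilic aldehyde (5-(enolexo)-exo-trig, as in the closure of 6-oxoheptanal to 1-acetylcyclopentene), gives the cyclopentenyl ketone without creating a stereocentre.

Step 6
Reactants: 12 1-[(1S,2S,5R)-6,6-dimethylspiro[bicyclo[3.1.1]heptane-2,1′-cyclopent[2]en]-2′-yl]propan-1-one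
Product: 14 1-[(1S,2S,5R,2′R,3′R)-6,6-dimethyl-3′-(propan-2-yl)spiro[bicyclo[3.1.1]heptane-2,1′-cyclopentan]-2′-yl]propan-1-one (trans), via cis ketone 13 (not isolated)
Conditions: i-PrMgBr, CuBr·SMe2 (5 mol %), 1-[2-(diphenylphosphino)ferrocenyl]ethyldicyclohexylphosphine (6 mol %, antipode matched to the required C3′ face), t-BuOMe, −78 °C; aq. NH4Cl; then NaOMe (0.2 equiv), MeOH, 25 °C
Reagents that add atoms: isopropylmagnesium bromide, CC(C)[Mg]Br
Why: Copper-catalysed asymmetric conjugate addition of a Grignard reagent to an enone: the spiro centre is 1,3 to the attacked carbon and should bias the faces only weakly, so the chiral diphosphine–copper complex sets C3′ (isopropyl on the cyclopentane face that carries pinane C3, not the bridgehead C1); methoxide then equilibrates C2′ to the trans ketone, a centre that is planarised again in step 7.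

Step 7
Reactants: 14 1-[(1S,2S,5R,2′R,3′R)-6,6-dimethyl-3′-(propan-2-yl)spiro[bicyclo[3.1.1]heptane-2,1′-cyclopentan]-2′-yl]propan-1-one; 15 dimethyl 2,2-dimethylpropanedioate
Product: 17 (1S,2R,5R,2′R,3′R)-4″-hydroxy-3″,5″,5″,6,6-pentamethyl-3′-(propan-2-yl)dispiro[bicyclo[3.1.1]heptane-2,1′-cyclopentane-2′,1″-cyclohex[3]ene]-2″,6″-dione, via diketo ester 16 (not isolated)
Conditions: LiN(i-Pr)2 (2.2 equiv), THF, −78 °C; add 15, −78 → 0 °C; then LiN(i-Pr)2 (1.5 equiv), DMPU, −78 → 25 °C; aq. HCl
Reagents that add atoms: none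
Why: LiN(i-Pr)2 deprotonates 14 only at the ethyl CH2 (the other α-position is a tertiary C–H between the quaternary spiro carbon and C3′), this enolate undergoes a crossed Claisen condensation with one ester of the non-enolisable diester 15 to give 16 as its lithium 1,3-diketonate, and the second charge of base removes the only remaining α-hydrogen (C2′–H) so that the dianion carbon attacks the second ester, expels methoxide and forms the C1″–C6″ bond. The closest known reaction types are the γ-acylation of 1,3-diketone dianions and the Claisen cyclisation of 3,5-dioxo esters to cyclohexane-1,3,5-triones, the whole being the base-mediated counterpart of the Effenberger α,α′-annulation of a ketone with a malonyl unit. One ring is closed, the six-membered trione ring, by 6-(enolexo)-exo-trig attack of C2′ on the ester carbon C6″. The new quaternary stereocentre C2′ is controlled by the adjacent C3′ isopropyl group: the tethered ester should reach the planar dianion carbon from the face anti to isopropyl, which places C6″ trans and C2″ cis to isopropyl as in the target. The step needs regioselective enolisation, C- rather than O-acylation, and this facial preference: the first is secured by the steric difference between the two α-carbons, the second because the product (deprotonated at C3″ between two carbonyls) is the thermodynamic sink to which any pyran-2,4-dione is returned by the lithium methoxide present, and the third by the 1,2-relationship of isopropyl to the reacting carbon, which should outweigh the more remote pinane.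

Step 8
Reactants: 17 (1S,2R,5R,2′R,3′R)-4″-hydroxy-3″,5″,5″,6,6-pentamethyl-3′-(propan-2-yl)dispiro[bicyclo[3.1.1]heptane-2,1′-cyclopentane-2′,1″-cyclohex[3]ene]-2″,6″-dione
Product: 18 (1S,2R,5R,2′R,3′R)-4″-methoxy-3″,5″,5″,6,6-pentamethyl-3′-(propan-2-yl)dispiro[bicyclo[3.1.1]heptane-2,1′-cyclopentane-2′,1″-cyclohex[3]ene]-2″,6″-dione
Conditions: Me3SiCHN2, MeOH–toluene, 0 → 25 °C
Reagents that add atoms: (trimethylsilyl)diazomethane, C[Si](C)(C)C=[N+]=[N-]
Why: O-Methylation of a vinylogous acid with a diazoalkane: the enol oxygen at C4″ (flanked by CMe2) is more accessible than that at C2″ (flanked by the spiro carbon with its cis isopropyl group and the pinane), so the 4″-methyl ether should predominate, and no stereocentre is touched.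

**Compound list**
1 | (1R,5R)-(+)-β-pinene | C=C1CC[C@@H]2C[C@H]1C2(C)C | starting material
2 | secondary ozonide of 1 (spiro-1,2,4-trioxolane at C2, mixture at the spiro carbon) | C1OC2(OO1)CC[C@@H]3C[C@H]2C3(C)C | intermediate
3 | (1S,5R)-(−)-nopinone | O=C1CC[C@@H]2C[C@H]1C2(C)C | intermediate
4 | diethyl {2-[methoxy(methyl)amino]-2-oxoethyl}phosphonate | CCOP(=O)(CC(=O)N(C)OC)OCC | starting material
5 | (E)-2-[(1S,5R)-6,6-dimethylbicyclo[3.1.1]heptan-2-ylidene]-N-methoxy-N-methylacetamide | CON(C)C(=O)/C=C1\CC[C@@H]2C[C@H]1C2(C)C | intermediate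
6 | (E)-1-[(1S,5R)-6,6-dimethylbicyclo[3.1.1]heptan-2-ylidene]butan-2-one | CCC(=O)/C=C1\CC[C@@H]2C[C@H]1C2(C)C | intermediate
7 | [2-(1,3-dioxolan-2-yl)ethyl]magnesium bromide | Br[Mg]CCC1OCCO1 | starting material
8 | trimethylsilyl enol ether of 9 (acetal arm anti to the gem-dimethyl bridge) | CCC(O[Si](C)(C)C)=C[C@@]1(CCC2OCCO2)CC[C@@H]2C[C@H]1C2(C)C | intermediate
9 | 1-{(1R,2S,5R)-2-[2-(1,3-dioxolan-2-yl)ethyl]-6,6-dimethylbicyclo[3.1.1]heptan-2-yl}butan-2-one | CCC(=O)C[C@@]1(CCC2OCCO2)CC[C@@H]2C[C@H]1C2(C)C | intermediate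
10 | 3-[(1R,2S,5R)-6,6-dimethyl-2-(2-oxobutyl)bicyclo[3.1.1]heptan-2-yl]propanal | CCC(=O)C[C@@]1(CCC=O)CC[C@@H]2C[C@H]1C2(C)C | intermediate
11 | 3′-hydroxy-2′-propanoyl spiro aldol (mixture at C2′ and C3′) | CCC(=O)C1C(O)CC[C@@]12CC[C@@H]3C[C@H]2C3(C)C | intermediate
12 | 1-[(1S,2S,5R)-6,6-dimethylspiro[bicyclo[3.1.1]heptane-2,1′-cyclopent[2]en]-2′-yl]propan-1-one | CCC(=O)C1=CCC[C@@]12CC[C@@H]3C[C@H]2C3(C)C | intermediate
13 | cis ketone, (2′S,3′R)-epimer of 14 | CCC(=O)[C@H]1[C@@H](C(C)C)CC[C@@]12CC[C@@H]3C[C@H]2C3(C)C | intermediate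
14 | 1-[(1S,2S,5R,2′R,3′R)-6,6-dimethyl-3′-(propan-2-yl)spiro[bicyclo[3.1.1]heptane-2,1′-cyclopentan]-2′-yl]propan-1-one | CCC(=O)[C@@H]1[C@@H](C(C)C)CC[C@@]12CC[C@@H]3C[C@H]2C3(C)C | intermediate
15 | dimethyl 2,2-dimethylpropanedioate | COC(=O)C(C)(C)C(=O)OC | starting material
16 | methyl 5-[(1S,2S,5R,2′R,3′R)-6,6-dimethyl-3′-(propan-2-yl)spiro[bicyclo[3.1.1]heptane-2,1′-cyclopentan]-2′-yl]-2,2,4-trimethyl-3,5-dioxopentanoate (C4 epimers/enol) | COC(=O)C(C)(C)C(=O)C(C)C(=O)[C@@H]1[C@@H](C(C)C)CC[C@@]12CC[C@@H]3C[C@H]2C3(C)C | intermediate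
17 | (1S,2R,5R,2′R,3′R)-4″-hydroxy-3″,5″,5″,6,6-pentamethyl-3′-(propan-2-yl)dispiro[bicyclo[3.1.1]heptane-2,1′-cyclopentane-2′,1″-cyclohex[3]ene]-2″,6″-dione | OC1=C(C)C(=O)[C@@]2(C(=O)C1(C)C)[C@@H](C(C)C)CC[C@@]21CC[C@@H]2C[C@H]1C2(C)C | intermediate
18 | (1S,2R,5R,2′R,3′R)-4″-methoxy-3″,5″,5″,6,6-pentamethyl-3′-(propan-2-yl)dispiro[bicyclo[3.1.1]heptane-2,1′-cyclopentane-2′,1″-cyclohex[3]ene]-2″,6″-dione | COC1=C(C)C(=O)[C@@]2(C(=O)C1(C)C)[C@@H](C(C)C)CC[C@@]21CC[C@@H]2C[C@H]1C2(C)C | target

Total step count: 8. Longest linear sequence: 8 steps (from 1).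

**Steps most likely to fail**

Step 7. The crossed Claisen on the hindered diester may be slow, the second deprotonation at the tertiary C2′–H may be incomplete, or closure may stop at O-acylation. The fallback sets out from 14. Its kinetic enolate is trapped (LiN(i-Pr)2, Me3SiCl) as the trimethylsilyl enol ether F1. F1 is treated with dimethylmalonyl dichloride in an Effenberger-type pyranone annulation (C-acylation at the ethyl carbon, then O-acylation) to give the 6-substituted 3,3,5-trimethyl-2H-pyran-2,4(3H)-dione F2. NaOMe in MeOH opens this enol lactone to the enolate of 16, and KOt-Bu in THF under thermodynamic Dieckmann conditions closes it, so the fallback comes back to the route at 17.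

Step 6. The α-substituted enone may react sluggishly with the chiral copper catalyst, or facial selectivity at C3′ may be poor. The fallback sets out from 12. Corey–Bakshi–Shibata reduction ((S)-2-methyl-CBS-oxazaborolidine, BH3·SMe2) gives the (R)-allylic alcohol F3, which is esterified (picolinic acid, DCC, DMAP) to the picolinate F4. Anti-SN2′ substitution with i-PrMgBr/CuBr·SMe2 transfers the carbinol chirality to C3′: allylic strain against the spiro carbon fixes the reactive conformer, and isopropyl enters anti to the leaving group, giving the (E)-ethylidenecyclopentane F5. Hydroboration–oxidation (BH3·THF; H2O2, NaOH) gives the secondary alcohol F6. Dess–Martin oxidation and NaOMe equilibration (through 13) bring the fallback back to the route at 14.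

Step 8. Methylation may occur at the wrong enol oxygen, or at carbon. The fallback sets out from 17, or from a mixture of 18 and the 2″-methoxy regioisomer F7. It replaces kinetic alkylation by thermodynamic enol-ether exchange (HC(OMe)3, MeOH, cat. camphorsulfonic acid, 40 °C). The two vinylogous esters interconvert through the dimethyl ketal, and the less congested 4″-ether should accumulate, so the fallback comes back to the route at 18.

**Further compounds**
F1 | step 7 | trimethylsilyl enol ether of 14 at the ethyl group | CC=C(O[Si](C)(C)C)[C@@H]1[C@@H](C(C)C)CC[C@@]12CC[C@@H]3C[C@H]2C3(C)C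
F2 | step 7 | 6-[(1S,2S,5R,2′R,3′R)-6,6-dimethyl-3′-(propan-2-yl)spiro[bicyclo[3.1.1]heptane-2,1′-cyclopentan]-2′-yl]-3,3,5-trimethyl-2H-pyran-2,4(3H)-dione | CC1=C([C@@H]2[C@@H](C(C)C)CC[C@@]23CC[C@@H]4C[C@H]3C4(C)C)OC(=O)C(C)(C)C1=O
F3 | step 6 | (R)-1-[(1S,2S,5R)-6,6-dimethylspiro[bicyclo[3.1.1]heptane-2,1′-cyclopent[2]en]-2′-yl]propan-1-ol | CC[C@@H](O)C1=CCC[C@@]12CC[C@@H]3C[C@H]2C3(C)C
F4 | step 6 | picolinate ester of F3 | CC[C@@H](OC(=O)c1ccccn1)C1=CCC[C@@]12CC[C@@H]3C[C@H]2C3(C)C
F5 | step 6 | (E)-2′-propylidene-3′-(propan-2-yl) spiro compound, isopropyl as in 14 | CC/C=C1\[C@@H](C(C)C)CC[C@@]12CC[C@@H]3C[C@H]2C3(C)C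
F6 | step 6 | 1-[cis-3′-(propan-2-yl)spiro[pinane-2,1′-cyclopentan]-2′-yl]propan-1-ol (carbinol epimers) | CCC(O)[C@H]1[C@@H](C(C)C)CC[C@@]12CC[C@@H]3C[C@H]2C3(C)C
F7 | step 8 | 2″-methoxy regioisomer of 18 (4″,6″-dione) | CC1=C(OC)[C@@]2(C(=O)C(C)(C)C1=O)[C@@H](C(C)C)CC[C@@]21CC[C@@H]2C[C@H]1C2(C)C
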